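Slowness here is a matter of counting: how many half-lives of the step from intermediate to target fit into the time allowed?

    intermediate ⇌ target (K1 = 0.65, k1 = 0.17 s⁻¹, Ea1 = 78.0 kJ mol⁻¹, ΔH1 = 1.00 kJ mol⁻¹)
    starting material + partner → intermediate + released group (k2 = 6.6 M⁻¹ s⁻¹, Ea2 = 53.0 kJ mol⁻¹)
    starting material + intermediate → side product (k3 = 6.4 M⁻¹ s⁻¹, Ea3 = 51.0 kJ mol⁻¹)
    intermediate ⇌ isomer of the product (K4 = 2.3, k4 = 0.0081 s⁻¹, Ea4 = 88.0 kJ mol⁻¹, ΔH4 = −27.0 kJ mol⁻¹)
    starting material + target ⇌ idle adduct, settled at all times (K5 = 35 M⁻¹, ΔH5 = 13.0 kJ mol⁻¹)
    (constants at 40 °C)

| flask | starting material | partner | temperature | time |
|---|---|---|---|---|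
| eta | 0.020 M | 0.0300 M | 15 °C | 8.0 s |
| gamma | 0.020 M | 0.0300 M | 40 °C | 8.0 s |
| zeta | 0.020 M | 0.0300 M | −10 °C | 8.0 s |

- in percentages every species weighs as the starting material in it: one idle adduct or side product counts as two
- for target the idle adduct is counted in
- the list of constants is for 40 °C, to be carried to other temperatures by the activation energies and enthalpies
- in an amount of target, one idle adduct counts as one target

- the flask that comes out highest in amount of target, in percent of the starting material charged, or "all alike" when all lie within 1.5 percentage points (eta / gamma / zeta / all alike)
- target at the end, in percent of the starting material charged, eta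
- target at the end, in percent of the starting material charged, gamma
- target at the end, in percent of the starting material charged, zeta

Intermediate and target relax towards their balance with both directions working together. In gamma that relaxation, by this step alone, has a half-life of 1.61 s, so the time holds n = 4.98 of them. Carried by the activation energy, the forward constant falls to 0.0126 s⁻¹ in eta and 5.73 × 10⁻⁴ s⁻¹ in zeta. With the enthalpy carried too, eta gets n = 0.378 and zeta n = 0.0176.

This n, the number of relaxation half-lives inside the time, says in words whether target has caught up with intermediate. Above one, this step alone brings free target towards the equilibrium constant times intermediate. Below one, target is still a trickle from a growing pool.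

Gamma has the greatest count, so we expect gamma to come out highest.

For a trickle we need a second clock, p, the partner step's constant times the partner charge times the time; this treats the step as pseudo-first-order. Intermediate grows as p, and target as the forward constant times the time times p, over 2. That gives 1.37% for eta and 0.00759% for zeta.

So one number was not enough. In gamma the same product gives 108%, more than the charge. There we take the balance share of what the partner step can turn over, leaving the idle adduct aside, and commit, as a rough estimate of the ceiling, to less than 31.3%.

The forecast gives gamma as highest, with 1.04% for eta, 18% for gamma and 0.0075% for zeta: “Gamma is highest, because step 1 is strongly temperature-sensitive”.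

The simulation gives gamma as highest, with 1.04% for eta, 18.1% for gamma and 0.00737% for zeta. In gamma the relaxation half-life by this step alone, 1.61 s, is shorter than the time of 8.0 s, and at n = 4.98 free target stands at 0.499 of intermediate, against an equilibrium constant of 0.65. Gamma read at 20 s has n = 12.4, and there the same ratio is 0.651.

Its constants are those of an exercise; the flask was simulated.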